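## The problem

1. Target 21 is a single cyclohexene ring with four contiguous oxygenated stereocentres (C6, C1, C2, C3); the ring is numbered here with C1 the quaternary carbinol carrying the hydroxymethyl carbon C7, C2 the free secondary carbinol, C3 and C6 the benzoate carbons and C4=C5 the alkene, and β denotes the ring face that holds C7 (α the face that holds O1).
2. In this frame 21 is (1S,2R,3R,6S): O2, O3, O6 and C7 all lie on the β face and O1 stands alone on the α face.
3. There is no ring fusion to lean on, so the quaternary centre C1 must act as the stereochemical hub: once C1 and C6 are fixed, the substituents on C1 have to steer the oxygenation of C2 and C3.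
4. Five hydroxyl groups must be told apart: only O3 and O6, both allylic, are benzoylated, while the tertiary O1, the neopentyl-type O2 and the primary O7 stay free.
5. The esters are the fragile part: a benzoate on O3 can migrate to the cis O2 and one on O6 to O7 under base, both are allylic esters that zerovalent palladium would ionise, and neither can be carried β to a ketone.
6. Several intermediates are fragile as well: a 4-(hydroxymethyl)cyclohexadienone rearomatises by loss of formaldehyde when O7 is deprotonated, and β-oxygenated ketones eliminate under base.
7. The enabling feature is that C1 with O1 and C7 is the para carbon of dearomatised 4-hydroxybenzyl alcohol: in dienone 5 the C2=C3 and C5=C6 enone arms are enantiotopic, and O6 of the target is 1,3-related and cis to O7, so an oxygen tethered to O7 through one boron atom can be delivered to C6 and fix C6 and C1 in one ring closure.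

## Retrosynthesis

**Si–O bonds and the O3 ester.** Target 21 is first traced to bis-silyl ether 20 by cutting only two O–Si bonds, so that the last step is a deprotection with acidic fluoride, under which benzoates do not migrate. In 20 the O3–C(=O) bond is cut to give diol 19 and benzoyl chloride 16. Cutting both ester bonds at once, back to a 2,3,6-triol, was set aside because O2 and O6 both sit next to the quaternary C1 and cannot be told apart. With O6 already acylated, the forward reaction only has to prefer the allylic O3 over O2, which is wedged between C1 (OTBS, CH2OTBDPS) and C3. Diol 19 comes from acetonide 18 by hydrolysis of the C2/C3 dioxolane.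

**The O6 ester and the O7 silyl ether.** In 18 the O6–C(=O) bond and then the O7–Si bond are cut, through silyl ether 17, to 6,7-diol 15 and 16. A primary and a hindered secondary hydroxyl are safely distinguished by a bulky silyl chloride, and TBDPS is chosen because it must outlast the acid that later opens the dioxolane. Diol 15 results from opening only the six-membered acetonide of bis-acetonide 14. Compared with 18, 14 lacks an ester and a silyl group and is a compact tricyclic ether whose only reactive site is the alkene. The forward step must hydrolyse the 1,3-dioxane and leave the cis-fused dioxolane, which is the usual order of reactivity.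

**The C4–H bond.** Alkene 14 is cut at C4–H to enol triflate 13, and this at O–S to ketone 12, so that C4=C5 derives from a C4 carbonyl group. This is preferred to a C2=C3/C4=C5 diene precursor, which would pose a choice between two alkenes in the dihydroxylation, and to dehydration of a C4 alcohol, whose direction (toward C3 or C5) is not controlled. A carbonyl para to C1 is exactly what a dearomatised phenol leaves behind, so the cut points to the starting material. The forward steps must enolise 12 toward the C5 methylene and not toward the oxygenated C3, trap the enolate before O6 is lost by β-elimination, and reduce the triflate without touching allylic oxygen. No ester may be present at this stage, which is why the benzoates come later.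

**The C2–O and C3–O bonds.** After removal of the dioxolane (12 back to diol 11), both C–O bonds are cut together as a syn-dihydroxylation of enone 10. This removes two stereocentres and leaves a substrate with a single alkene; cutting the bonds one at a time (epoxide opening) would give the trans diol instead. The forward reaction must bring osmium to the β face, anti to O1. In 10 the gem-dimethyl acetal locks the bicycle so that the OTBS group is pseudoaxial on the α face next to C2, which is why the boronate is exchanged for an acetonide before this step and not after it.

**The C6–O6 bond (key disconnection).** Acetonide 10 is the protected form of diol 9, itself released from boronate 8. In 8 the C6–O bond is cut: the ring opens to hemiester 7, which is dienone 5 esterified at O7 by phenylboronic acid 6. This cut is preferred to an intermolecular oxygenation of C6, because the tether guarantees both the regiochemistry and the cis relation of O6 to C7. It is also preferred to a tether from O1, which would place the new oxygen cis to O1, on the wrong face. The simplification is large: 5 is achiral and both stereocentres of 8 arise in one bond-forming event. The forward reaction asks a chiral amine–thiourea to select one of two enantiotopic enone arms; the face is a matter of reach, not of selectivity.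

**The C1–O1 bond.** Dienone 5 needs O1 silylated and O7 free, the reverse of what direct silylation of a primary/tertiary diol gives. It is therefore traced to bis-silyl ether 4 (selective loss of the primary group), to para-quinol 3 and, by cutting C1–O1, to phenol 2, the monosilyl ether of 4-hydroxybenzyl alcohol 1. Adding the hydroxymethyl carbon to a quinone monoketal would reach the same quinol but needs an alkoxymethyl-metal reagent, whereas the dearomatisation uses the carbon skeleton as purchased. The forward oxidation must deliver water to the para carbon of the phenol.

## Roads not taken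

Alternative 1: The ring is cut at C1–O1 and C6–O6 together, back to benzoic acid A1. In the forward key step, whole cells of a blocked Cupriavidus necator mutant expressing benzoate 1,2-dioxygenase add dioxygen across the ipso and ortho carbons and give the diene diol acid A2.
- **Merits:** One step from an aromatic commodity creates the quaternary carbinol and carries all seven carbons (C7 as the carboxyl group). With the ortho carbon read as C6, A2 already has the C1 configuration of 21, and its enantiopurity is enzymatic. In steps to an enantiopure intermediate this road is clearly better than the chosen one (one step against five) and needs no catalyst optimisation.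
- **Weak points:** The enzymatic dihydroxylation is cis, so O6 of A2 lies on the face of O1, whereas in 21 both ring neighbours of C1 carry oxygen trans to O1. The carbinol next to the quaternary centre would have to be inverted on a cyclohexadienol that aromatises readily by dehydration; a Mitsunobu esterification (with A1 as the acid) could in principle install the benzoate with inversion, but SN2′ attack and elimination compete. The diene must then be dihydroxylated at C2=C3, the more hindered alkene next to the quaternary carbon, while C4=C5 is spared; the carboxyl group must be reduced; and a fermentation with a mutant strain is required.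
- **Comparison:** Against the shorter access, the chosen plan builds the trans O1/O6 relation directly through the O7 tether, has a single alkene at the dihydroxylation stage and uses only ordinary laboratory reagents.

Alternative 2: The cut is made at C1–O1 and C2–O as an oxirane, with the C4=C5 alkene masked in a Diels–Alder adduct. In the forward key step, alkaline peroxide adds to C2 of the norbornene-fused ene-dione A3 from its convex face and the resulting C1 enolate closes on oxygen to give epoxide A4.
- **Merits:** The rigid adduct gives dependable facial control for the epoxidation and for later carbonyl reductions, which are expected from the convex face and would place O3 and O6 trans to the epoxide oxygen. Opening the oxirane at C2 with inversion would give O2 trans to O1, as 21 requires. The oxygens are differentiated by oxidation level: the two hydroxyls that arise from the ketones are exactly those to be benzoylated, while O1 and O2 stay masked in the oxirane. This road therefore needs fewer protecting-group operations than the chosen one, a real advantage.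
- **Weak points:** A3 is chiral and the key step only relays its configuration, so the absolute sense must be obtained by a resolution or a separate asymmetric cycloaddition. The alkene is released by a retro-Diels–Alder reaction at high temperature, at a stage carrying either allylic benzoates (prone to acyloxy shifts and elimination) or a sensitive epoxy ketone. The final hydrolytic opening must occur at the secondary C2 and not at the tertiary C1, which acid prefers.
- **Comparison:** The chosen plan creates chirality by catalysis on an achiral substrate, runs at or below 60 °C throughout and has no regiochemical question in an epoxide opening. It pays for this with more protecting-group steps.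

Alternative 3: The cut is a carbon–carbon bond, C1–C6. A sugar-derived 2-alkoxyglycal carrying an E-alkoxyvinyl arm undergoes a thermal [3,3] shift that forms C1–C6, breaks the ring C–O bond and closes the carbocycle, releasing C7 as the aldehyde of A5.
- **Merits:** A5 has all four stereocentres in the configuration of 21, the C4=C5 alkene in place, O2/O3 already set apart from O1/O6 and its absolute configuration from the chiral pool. After its key step this road is further advanced than the chosen one after step 5, which still has to add O2 and O3 and remove the carbonyl group.
- **Weak points:** The rearrangement substrate, a doubly enol-etherified glycal with a geometrically pure side arm, needs a long carbohydrate sequence. The configuration at C6 depends on the chair or boat shape of the transition state and on the E geometry. The electron-rich bis-enol ether has to be heated. After A5 the aldehyde must be reduced, two PMB ethers removed, and the O3/O2 and O6/O7 differentiations remain the same as in the chosen plan.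
- **Comparison:** The chosen plan reaches its key-step substrate in four simple steps from a cheap phenol and sets its stereochemistry by catalysis; its sequence after the key step is longer than that from A5.

Key step: step 5

Assumption: the sense of enantioselection of cinchona-derived amine–thioureas on this new dienone cannot be read from the structures; the catalyst is defined as the pseudoenantiomer, quinine- or quinidine-derived, that favours the (1R,6S)-boronate 8.

Names of ring compounds use the route numbering and the β/α convention defined above; TBS = tert-butyldimethylsilyl, TBDPS = tert-butyldiphenylsilyl.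

## Route

Step 1
Reactants: 1 4-hydroxybenzyl alcohol
Product: 2 4-[(tert-butyldimethylsilyloxy)methyl]phenol
Conditions: TBSCl (1.05 equiv), imidazole, DMF, 0 °C
Reagents that add atoms: tert-butyldimethylsilyl chloride, CC(C)(C)[Si](C)(C)Cl
Why: Chemoselective O-silylation: with one equivalent of silyl chloride under imidazole catalysis the aliphatic benzylic hydroxyl should be silylated in preference to the phenol, and any aryl silyl ether is the more base-labile one and is cleaved back on mild basic work-up.

Step 2
Reactants: 2 4-[(tert-butyldimethylsilyloxy)methyl]phenol
Product: 3 4-hydroxy-4-[(tert-butyldimethylsilyloxy)methyl]cyclohexa-2,5-dien-1-one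
Conditions: PhI(OAc)2, MeCN/H2O (3:1), 0 °C
Reagents that add atoms: water, O
Why: Oxidative dearomatisation of a para-substituted phenol with a trivalent iodine reagent: ligand exchange at iodine, loss of iodobenzene and capture of the phenoxenium-type intermediate by water at the para carbon should give the para-quinol. The silyl ether on O7 keeps C7 from leaving as formaldehyde and should survive brief contact with dilute acetic acid at 0 °C.

Step 3
Reactants: 3 4-hydroxy-4-[(tert-butyldimethylsilyloxy)methyl]cyclohexa-2,5-dien-1-one
Product: 4 4-(tert-butyldimethylsilyloxy)-4-[(tert-butyldimethylsilyloxy)methyl]cyclohexa-2,5-dien-1-one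
Conditions: TBSOTf, 2,6-lutidine, CH2Cl2, −78 to 0 °C
Reagents that add atoms: tert-butyldimethylsilyl triflate, CC(C)(C)[Si](C)(C)OS(=O)(=O)C(F)(F)F
Why: Silyl triflate/2,6-lutidine silylation of a tertiary alcohol; the cross-conjugated dienone has no enolisable hydrogen, so only O1 should react.

Step 4
Reactants: 4 4-(tert-butyldimethylsilyloxy)-4-[(tert-butyldimethylsilyloxy)methyl]cyclohexa-2,5-dien-1-one
Product: 5 4-(tert-butyldimethylsilyloxy)-4-(hydroxymethyl)cyclohexa-2,5-dien-1-one
Conditions: AcOH/THF/H2O (3:1:1), rt
Reagents that add atoms: none
Why: Acid-catalysed solvolysis discriminates silyl ethers by steric access, so the primary TBS ether should be cleaved while the tertiary one is inert. The acidic medium avoids the O7 alkoxide that would trigger silyl migration from O1 to O7 or loss of formaldehyde with rearomatisation.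

Step 5
Reactants: 5 4-(tert-butyldimethylsilyloxy)-4-(hydroxymethyl)cyclohexa-2,5-dien-1-one; 6 phenylboronic acid
Product: 8 (1R,6S)-cyclohex-2-en-4-one carrying OTBS on C1 and a phenylboronate bridging O6 and O7 (cis-fused 2-phenyl-1,3,2-dioxaborinane; O6 and C7 both β), via boronic hemiester 7 (not isolated)
Conditions: 9-amino-9-deoxy-epi-quinine- or 9-amino-9-deoxy-epi-quinidine-derived 3,5-bis(trifluoromethyl)phenyl thiourea (10 mol %, pseudoenantiomer as required for (1R,6S)-8), 4 Å molecular sieves, toluene, rt
Reagents that add atoms: none
Why: Boronic acid 6 should condense with the only free hydroxyl of 5 to give hemiester 7 (the sieves take up the water); the quinuclidine nitrogen of the catalyst binds boron and turns the remaining B–OH into a nucleophilic boronate oxygen while the thiourea hydrogen-bonds the dienone carbonyl, and intramolecular oxa-Michael addition to C6 followed by protonation at C5 closes the dioxaborinane. The closest known reaction type is the amine–thiourea-catalysed oxa-Michael addition of boronic acid hemiesters to γ- and δ-hydroxy enones, taken together with catalytic oxa-Michael desymmetrisation of 4,4-disubstituted cyclohexadienones. The one ring formed is six-membered and closes in the 6-exo-trig mode. C6 is set relative to C1 by the tether: the O7–B–O chain hangs from C7 and is only three atoms long, so it can reach C6 solely on the face that carries C7, which makes the ring fusion cis (O6 β, trans to O1). C1 becomes stereogenic in the same event and its absolute sense is set by the catalyst, which has to pick the pro-S enone arm (the one that becomes C5–C6). The step therefore needs enantiotopic-group selectivity from the catalyst and face selectivity from the tether; the substrate secures the latter and, through the silyl group on O1, removes the only other hydroxyl that could have formed a five-membered boronate and delivered oxygen cis to O1. Near-neutral conditions at room temperature should keep 5 from losing formaldehyde by rearomatisation and the TBS group from shifting to O7.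

Step 6
Reactants: 8 cis-fused O6/O7 phenylboronate enone
Product: 10 6,7-O-isopropylidene-1-O-TBS enone (cis-fused 2,2-dimethyl-1,3-dioxane on the cyclohex-2-en-4-one; O6 and C7 β), via diol enone 9 (not isolated)
Conditions: H2O2 (30% aq.), pH 7 phosphate buffer, THF, 0 °C; then crude diol, 2-methoxypropene, PPTS (cat.), CH2Cl2, 0 °C
Reagents that add atoms: 2-methoxypropene, COC(C)=C
Why: Arylboronates are oxidised by H2O2 at neutral pH (aryl shift from boron to oxygen, then hydrolysis), which should free the 1,3-diol without the hydroperoxide anion needed for enone epoxidation. The diol is trapped at once by acid-catalysed acetalisation before the β-hydroxy ketone can eliminate. The acetonide is chosen because its axial methyl forces C5 equatorial on the dioxane chair and thereby the OTBS group pseudoaxial on the α face of the enone; no stereocentre is touched.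

Step 7
Reactants: 10 6,7-O-isopropylidene-1-O-TBS enone
Product: 11 2β,3β-dihydroxy-6,7-O-isopropylidene-1-O-TBS-cyclohexan-4-one
Conditions: OsO4 (5 mol %), NMO, acetone/H2O (8:1), rt
Reagents that add atoms: N-methylmorpholine N-oxide, C[N+]1([O-])CCOCC1; water, O; osmium tetroxide (catalytic oxygen carrier), O=[Os](=O)(=O)=O
Why: Catalytic syn-dihydroxylation of the enone alkene. The pseudoaxial OTBS group on the allylic carbon C1 blocks the α face, and osmylation anti to an allylic oxygen is the normal preference, so both new hydroxyls should enter on the β face, cis to C7 and O6. The suprafacial [3+2] addition makes O2 and O3 cis to each other.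

Step 8
Reactants: 11 2β,3β-dihydroxy-6,7-O-isopropylidene-1-O-TBS-cyclohexan-4-one
Product: 12 2,3:6,7-di-O-isopropylidene-1-O-TBS-cyclohexan-4-one
Conditions: 2,2-dimethoxypropane, PPTS (cat.), acetone, rt
Reagents that add atoms: 2,2-dimethoxypropane, COC(C)(C)OC
Why: Acid-catalysed transketalisation closes the cis-2,3-diol to a five-membered dioxolane. This masks both hydroxyls for the enolate step, and the cis ring fusion protects C3 from epimerisation next to the ketone.

Step 9
Reactants: 12 2,3:6,7-di-O-isopropylidene-1-O-TBS-cyclohexan-4-one
Product: 13 C4 enol triflate of 12 (C4=C5 alkene bearing OTf on C4)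
Conditions: KN(SiMe3)2, PhNTf2, THF, −78 °C
Reagents that add atoms: N-phenylbis(trifluoromethanesulfonimide), O=S(=O)(N(c1ccccc1)S(=O)(=O)C(F)(F)F)C(F)(F)F
Why: Kinetic deprotonation with a hindered amide base should take the C5 methylene and not the oxygen-bearing, acetal-flanked C3, and the potassium enolate is O-triflated by PhNTf2 (enol triflate formation). At −78 °C trapping should outrun β-elimination of the acetal oxygen O6.

Step 10
Reactants: 13 C4 enol triflate
Product: 14 2,3:6,7-di-O-isopropylidene-1-O-TBS-cyclohex-4-ene
Conditions: Pd(OAc)2 (5 mol %), PPh3, HCO2H, Et3N, DMF, 60 °C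
Reagents that add atoms: none
Why: Palladium-catalysed formate reduction of an enol triflate: zerovalent palladium formed in situ inserts into the C4–O bond, formate replaces triflate, CO2 is lost and reductive elimination forms C4–H with the C4=C5 alkene left in place. The allylic oxygens on C3 and C6 are acetal ethers and should not ionise.

Step 11
Reactants: 14 2,3:6,7-di-O-isopropylidene-1-O-TBS-cyclohex-4-ene
Product: 15 2,3-O-isopropylidene-1-O-TBS-cyclohex-4-ene-6β,7-diol
Conditions: AcOH/THF/H2O (2:1:1), rt
Reagents that add atoms: none
Why: Selective acetal hydrolysis: the six-membered acetonide, strained by its axial methyl, should hydrolyse much faster than the cis-fused dioxolane, as in the selective opening of 4,6- over 2,3-O-isopropylidene groups in pyranosides. The tertiary TBS ether is inert to aqueous acetic acid.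

Step 12
Reactants: 15 2,3-O-isopropylidene-1-O-TBS-cyclohex-4-ene-6β,7-diol; 16 benzoyl chloride
Product: 18 6-O-benzoyl-7-O-TBDPS-2,3-O-isopropylidene-1-O-TBS-cyclohex-4-ene, via silyl ether 17 (not isolated)
Conditions: TBDPSCl (1.1 equiv), Et3N, DMAP (cat.), CH2Cl2, 0 °C to rt; then BzCl, DMAP, rt
Reagents that add atoms: tert-butyldiphenylsilyl chloride, CC(C)(C)[Si](Cl)(c1ccccc1)c1ccccc1
Why: The bulky silyl chloride should take only the primary O7, after which benzoyl chloride with DMAP (nucleophilic catalysis through the N-benzoylpyridinium ion) acylates the remaining hindered secondary allylic O6. No bond to C6 is broken, so its configuration is kept, and with O1 and O7 silylated the new ester has no free neighbour to migrate to.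

Step 13
Reactants: 18 6-O-benzoyl-7-O-TBDPS-2,3-O-isopropylidene-1-O-TBS-cyclohex-4-ene
Product: 19 6-O-benzoyl-7-O-TBDPS-1-O-TBS-cyclohex-4-ene-2β,3β-diol
Conditions: TFA/H2O (9:1), CH2Cl2, 0 °C
Reagents that add atoms: none
Why: Aqueous acid hydrolysis of the dioxolane. TBDPS is the silyl ether chosen for O7 because it withstands aqueous TFA at 0 °C, the benzoate is acid-stable, and loss of the tertiary TBS group, should it occur, would be harmless.

Step 14
Reactants: 19 6-O-benzoyl-7-O-TBDPS-1-O-TBS-cyclohex-4-ene-2β,3β-diol; 16 benzoyl chloride
Product: 20 3,6-di-O-benzoyl-7-O-TBDPS-1-O-TBS-cyclohex-4-en-2β-ol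
Conditions: BzCl (1.1 equiv), pyridine, CH2Cl2, −40 to 0 °C
Reagents that add atoms: none
Why: Kinetic monoacylation of a vicinal diol with a slight excess of acid chloride and no DMAP: O3 is allylic and flanked by the sp2 carbon C4, whereas O2 is wedged between the quaternary C1 (OTBS, CH2OTBDPS) and C3, so the ester should form at O3. A cold, slightly acidic work-up avoids O3-to-O2 migration.

Step 15
Reactants: 20 3,6-di-O-benzoyl-7-O-TBDPS-1-O-TBS-cyclohex-4-en-2β-ol
Product: 21 (1S,2R,3R,6S)-1-(hydroxymethyl)cyclohex-4-ene-1,2,3,6-tetrol 3,6-dibenzoate (CNP0212417.6)
Conditions: HF (48% aq.), MeCN, 0 °C to rt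
Reagents that add atoms: none
Why: Acidic fluoride desilylation should remove the primary TBDPS and the tertiary TBS ether in one operation. An acidic fluoride source is used because basic fluoride would promote benzoate migration to the neighbouring free hydroxyls; no stereocentre is involved.

## Compound list

1 | 4-hydroxybenzyl alcohol | OCc1ccc(O)cc1 | starting material
2 | 4-[(tert-butyldimethylsilyloxy)methyl]phenol | CC(C)(C)[Si](C)(C)OCc1ccc(O)cc1 | intermediate
3 | 4-hydroxy-4-[(tert-butyldimethylsilyloxy)methyl]cyclohexa-2,5-dien-1-one | O=C1C=CC(O)(CO[Si](C)(C)C(C)(C)C)C=C1 | intermediate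
4 | 4-(tert-butyldimethylsilyloxy)-4-[(tert-butyldimethylsilyloxy)methyl]cyclohexa-2,5-dien-1-one | O=C1C=CC(O[Si](C)(C)C(C)(C)C)(CO[Si](C)(C)C(C)(C)C)C=C1 | intermediate
5 | 4-(tert-butyldimethylsilyloxy)-4-(hydroxymethyl)cyclohexa-2,5-dien-1-one | O=C1C=CC(CO)(O[Si](C)(C)C(C)(C)C)C=C1 | intermediate
6 | phenylboronic acid | OB(O)c1ccccc1 | starting material
7 | O7 phenylboronic hemiester of 5 (not isolated) | O=C1C=CC(COB(O)c2ccccc2)(O[Si](C)(C)C(C)(C)C)C=C1 | intermediate
8 | (1R,6S) cis-fused O6/O7 phenylboronate enone with OTBS on C1 | O=C1C=C[C@@]2(O[Si](C)(C)C(C)(C)C)COB(c3ccccc3)O[C@H]2C1 | intermediate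
9 | 1-O-TBS-6β-hydroxy-1-(hydroxymethyl)cyclohex-2-en-4-one (not isolated) | O[C@H]1CC(=O)C=C[C@@]1(O[Si](C)(C)C(C)(C)C)CO | intermediate
10 | 6,7-O-isopropylidene-1-O-TBS enone | CC2(C)O[C@H]1CC(=O)C=C[C@@]1(O[Si](C)(C)C(C)(C)C)CO2 | intermediate
11 | 2β,3β-dihydroxy-6,7-O-isopropylidene-1-O-TBS-cyclohexan-4-one | CC2(C)O[C@H]1CC(=O)[C@@H](O)[C@@H](O)[C@@]1(O[Si](C)(C)C(C)(C)C)CO2 | intermediate
12 | 2,3:6,7-di-O-isopropylidene-1-O-TBS-cyclohexan-4-one | CC2(C)O[C@H]1CC(=O)[C@@H](O3)[C@@H](OC3(C)C)[C@@]1(O[Si](C)(C)C(C)(C)C)CO2 | intermediate
13 | C4 enol triflate of 12 (C4=C5) | CC2(C)O[C@H]1C=C(OS(=O)(=O)C(F)(F)F)[C@@H](O3)[C@@H](OC3(C)C)[C@@]1(O[Si](C)(C)C(C)(C)C)CO2 | intermediate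
14 | 2,3:6,7-di-O-isopropylidene-1-O-TBS-cyclohex-4-ene | CC2(C)O[C@H]1C=C[C@@H](O3)[C@@H](OC3(C)C)[C@@]1(O[Si](C)(C)C(C)(C)C)CO2 | intermediate
15 | 2,3-O-isopropylidene-1-O-TBS-cyclohex-4-ene-6β,7-diol | O[C@H]1C=C[C@@H](O2)[C@@H](OC2(C)C)[C@@]1(O[Si](C)(C)C(C)(C)C)CO | intermediate
16 | benzoyl chloride | O=C(Cl)c1ccccc1 | starting material
17 | 7-O-TBDPS ether of 15 (not isolated) | O[C@H]1C=C[C@@H](O2)[C@@H](OC2(C)C)[C@@]1(O[Si](C)(C)C(C)(C)C)CO[Si](c3ccccc3)(c4ccccc4)C(C)(C)C | intermediate
18 | 6-O-benzoyl-7-O-TBDPS-2,3-O-isopropylidene-1-O-TBS-cyclohex-4-ene | O=C(c5ccccc5)O[C@H]1C=C[C@@H](O2)[C@@H](OC2(C)C)[C@@]1(O[Si](C)(C)C(C)(C)C)CO[Si](c3ccccc3)(c4ccccc4)C(C)(C)C | intermediate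
19 | 6-O-benzoyl-7-O-TBDPS-1-O-TBS-cyclohex-4-ene-2β,3β-diol | O=C(c5ccccc5)O[C@H]1C=C[C@@H](O)[C@@H](O)[C@@]1(O[Si](C)(C)C(C)(C)C)CO[Si](c3ccccc3)(c4ccccc4)C(C)(C)C | intermediate
20 | 3,6-di-O-benzoyl-7-O-TBDPS-1-O-TBS-cyclohex-4-en-2β-ol | O=C(c5ccccc5)O[C@H]1C=C[C@@H](OC(=O)c2ccccc2)[C@@H](O)[C@@]1(O[Si](C)(C)C(C)(C)C)CO[Si](c3ccccc3)(c4ccccc4)C(C)(C)C | intermediate
21 | (1S,2R,3R,6S)-1-(hydroxymethyl)cyclohex-4-ene-1,2,3,6-tetrol 3,6-dibenzoate | O=C(O[C@H]1C=C[C@@H](OC(=O)c2ccccc2)[C@@H](O)[C@@]1(O)CO)c1ccccc1 | target

## Step count and least certain steps

Total: 15 steps. Longest linear sequence: 15 steps from 1 (6 and 16 enter as purchased reagents).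

**Step 5 (key step).** The likeliest failure is insufficient discrimination between the two enantiotopic enone arms. The catalyst class was developed on acyclic hydroxy enones, and here it must tell apart two arms that differ only in their spatial relation to the OTBS and CH2O–B groups; slow turnover would also give time for loss of formaldehyde. The fallback keeps the C6–O bond and the six-membered ring but changes the tether atom from boron to carbon and the catalyst to a chiral phosphoric acid. Starting from 5, an acetalisation/oxa-Michael cascade with 4-methoxybenzaldehyde forms the hemiacetal on O7 and adds its hydroxyl to C6, giving the p-methoxybenzylidene acetal enone F1. Mild aqueous acetic acid hydrolyses F1 to diol 9, which is acetalised as in step 6, so the route is rejoined at 10.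

**Step 7.** The risk is poor facial selectivity in the osmylation if the axial O6 on the β face counters the shielding of the α face by the OTBS group, or slow reaction of the electron-poor, hindered alkene. The fallback replaces steric control by hydrogen-bond direction. Starting from 8, diol 9 is isolated after the peroxide cleavage and treated with stoichiometric OsO4·TMEDA in CH2Cl2 at −78 °C; the two β-face hydroxyls on C7 and C6 bind the reagent and deliver it to the β face. Reductive work-up with aqueous NaHSO3 gives the tetraol ketone F2, and one acetalisation with 2,2-dimethoxypropane/PPTS converts F2 into 12, where the route is rejoined.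

**Step 9.** Enolisation may go toward C3, or the C5 enolate may expel the axial acetal oxygen O6 before it is triflated. The fallback avoids an enolate altogether. Starting from 12, hydrazine hydrate gives the hydrazone F3, and iodine with tetramethylguanidine (Barton vinyl iodide synthesis) converts it into the C4 vinyl iodide F4, elimination being expected toward the unoxygenated C5. Reduction of the C–I bond with the Pd(OAc)2/PPh3/formate system of step 10 returns the route at 14.

**Step 14.** Over-acylation, acylation at O2, or ester migration between the cis hydroxyls would erode the regioselectivity. The fallback activates the diol through tin. Starting from 19, Bu2SnO in refluxing toluene forms the 2,3-O-dibutylstannylene acetal F5, in which the oxygen remote from the quaternary centre is the more nucleophilic; benzoyl chloride at 0 °C then acylates O3 and gives 20.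

**Step 15.** Cleavage of the tertiary TBS ether may be slow, and the prolonged exposure this demands would give time for benzoate migration to O2, O7 or O1. The fallback removes this silyl group before any ester is present. Starting from 14, TBAF in THF gives the tertiary alcohol F6. The operations of steps 11 to 14 are then repeated with O1 free: selective hydrolysis to the triol F7, silylation of O7 to the silyl ether F8 and benzoylation of O6 to the monobenzoate F9 (the tertiary hydroxyl does not acylate under these conditions), hydrolysis of the dioxolane to the triol F10, and selective benzoylation of O3 to the dibenzoate F11. HF·pyridine in THF, which now has only a primary silyl ether to cleave, converts F11 into 21.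

**Step 2.** The dearomatisation may be low-yielding through ortho attack of water, over-oxidation, or decomposition of the quinol in the acetic acid set free. The fallback changes the oxidant and the mechanism. Starting from 2, singlet oxygen generated from KHSO5 (as the triple salt 2KHSO5·KHSO4·K2SO4) and NaHCO3 in aqueous MeCN adds to the para position and gives the hydroperoxide F12; reduction with PPh3 returns the route at 3.

## Further compounds

F1 | step 5 | 6,7-O-(4-methoxybenzylidene)-1-O-TBS enone (aryl-equatorial epimer drawn; the acetal centre is lost on hydrolysis) | COc3ccc(cc3)[C@H]2O[C@H]1CC(=O)C=C[C@@]1(O[Si](C)(C)C(C)(C)C)CO2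
F2 | step 7 | 1-O-TBS-2β,3β,6β-trihydroxy-1-(hydroxymethyl)cyclohexan-4-one | O[C@H]1CC(=O)[C@@H](O)[C@@H](O)[C@@]1(O[Si](C)(C)C(C)(C)C)CO
F3 | step 9 | hydrazone of ketone 12 | CC2(C)O[C@H]1CC(=NN)[C@@H](O3)[C@@H](OC3(C)C)[C@@]1(O[Si](C)(C)C(C)(C)C)CO2
F4 | step 9 | C4 vinyl iodide (C4=C5) of the bis-acetonide | CC2(C)O[C@H]1C=C(I)[C@@H](O3)[C@@H](OC3(C)C)[C@@]1(O[Si](C)(C)C(C)(C)C)CO2
F5 | step 14 | 2,3-O-dibutylstannylene acetal of 19 | O=C(c5ccccc5)O[C@H]1C=C[C@@H](O2)[C@@H](O[Sn]2(CCCC)CCCC)[C@@]1(O[Si](C)(C)C(C)(C)C)CO[Si](c3ccccc3)(c4ccccc4)C(C)(C)C
F6 | step 15 | 2,3:6,7-di-O-isopropylidene-cyclohex-4-en-1-ol (O1 free) | CC2(C)O[C@H]1C=C[C@@H](O3)[C@@H](OC3(C)C)[C@@]1(O)CO2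
F7 | step 15 | 2,3-O-isopropylidene-cyclohex-4-ene-1,6β,7-triol | O[C@H]1C=C[C@@H](O2)[C@@H](OC2(C)C)[C@@]1(O)CO
F8 | step 15 | 7-O-TBDPS-2,3-O-isopropylidene-cyclohex-4-ene-1,6β-diol | O[C@H]1C=C[C@@H](O2)[C@@H](OC2(C)C)[C@@]1(O)CO[Si](c3ccccc3)(c4ccccc4)C(C)(C)C
F9 | step 15 | 6-O-benzoyl-7-O-TBDPS-2,3-O-isopropylidene-cyclohex-4-en-1-ol | O=C(c5ccccc5)O[C@H]1C=C[C@@H](O2)[C@@H](OC2(C)C)[C@@]1(O)CO[Si](c3ccccc3)(c4ccccc4)C(C)(C)C
F10 | step 15 | 6-O-benzoyl-7-O-TBDPS-cyclohex-4-ene-1,2β,3β-triol | O=C(c5ccccc5)O[C@H]1C=C[C@@H](O)[C@@H](O)[C@@]1(O)CO[Si](c3ccccc3)(c4ccccc4)C(C)(C)C
F11 | step 15 | 3,6-di-O-benzoyl-7-O-TBDPS-cyclohex-4-ene-1,2β-diol | O=C(c5ccccc5)O[C@H]1C=C[C@@H](OC(=O)c2ccccc2)[C@@H](O)[C@@]1(O)CO[Si](c3ccccc3)(c4ccccc4)C(C)(C)C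
F12 | step 2 | 4-hydroperoxy-4-[(tert-butyldimethylsilyloxy)methyl]cyclohexa-2,5-dien-1-one | O=C1C=CC(OO)(CO[Si](C)(C)C(C)(C)C)C=C1
A1 | alternative 1 | benzoic acid | OC(=O)c1ccccc1
A2 | alternative 1 | (1S,2R)-1,2-dihydroxycyclohexa-3,5-diene-1-carboxylic acid | OC(=O)[C@]1(O)C=CC=C[C@H]1O
A3 | alternative 2 | endo norbornene-fused ene-dione bearing CH2OTBS on the alkene | O=C1C=C(CO[Si](C)(C)C(C)(C)C)C(=O)[C@@H]2[C@H]1[C@@H]1C=C[C@H]2C1
A4 | alternative 2 | convex-face C1–C2 epoxide of A3 | O=C1[C@@H]3O[C@]3(CO[Si](C)(C)C(C)(C)C)C(=O)[C@@H]2[C@H]1[C@@H]1C=C[C@H]2C1
A5 | alternative 3 | 1,6-bis(4-methoxybenzyloxy)-2,3-O-isopropylidene-cyclohex-4-ene-1-carbaldehyde | O=C[C@@]1(OCc3ccc(OC)cc3)[C@@H](OCc3ccc(OC)cc3)C=C[C@H]2OC(C)(C)O[C@@H]12
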